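**Strategy**

The 14-membered macrolactone (ring atoms C1–C13 plus the lactone oxygen) is disconnected across C6/C7: its E-trisubstituted C6(CH3)=C7H alkene, homoallylic to the C4 tertiary hydroxyl, is treated as a masked C6≡C7 alkyne. Ring-closing alkyne metathesis of an ester-tethered diyne with two methyl-capped alkynes makes the C6≡C7 bond and closes the ring in one operation, leaving the C10 exo-methylene/C11=C12 diene untouched. The precursor is the ester of a C1–C6 acid (C3 as silyl ether, C4 diol as acetonide) with a C7–C13 dienynol. C3 oxidation, acetonide removal, C4-hydroxyl-directed trans-hydrostannation and methyl-for-tin exchange then complete the target.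

Key step: step 18

Remark on the chemistry: carbons are numbered C1 (lactone carbonyl) to C13 (the CH(Et)O carbon); C3 is carried through the ring closure as its triethylsilyl ether and oxidised afterwards, because a 2-methyl-3-keto ester is C–H acidic, chelating and epimerisable at C2 in front of the molybdenum alkylidyne, while the skeleton and the bond formed stay the same.

**Route**

Step 1
Reactants: 1 2-methylenepropane-1,3-diol
Product: 2 2-{[(4-methoxybenzyl)oxy]methyl}prop-2-en-1-ol
Conditions: NaH (1 equiv), 4-MeOC6H4CH2Cl (1 equiv), Bu4NI (cat.), THF/DMF, 0 °C to rt; 1 in twofold excess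
Reagents that add atoms: 4-methoxybenzyl chloride COc1ccc(CCl)cc1
Why: Williamson etherification of a symmetric diol, in which the excess of cheap diol favours the mono-ether.

Step 2
Reactants: 2 2-{[(4-methoxybenzyl)oxy]methyl}prop-2-en-1-ol
Product: 3 [(2S)-2-{[(4-methoxybenzyl)oxy]methyl}oxiran-2-yl]methanol
Conditions: Ti(OiPr)4 (10 mol %), L-(+)-diethyl tartrate (12 mol %), t-BuOOH, 4 Å molecular sieves, CH2Cl2, –20 °C
Reagents that add atoms: tert-butyl hydroperoxide CC(C)(C)OO
Why: Sharpless asymmetric epoxidation of a 2-substituted allylic alcohol, in which the titanium L-(+)-tartrate complex delivers oxygen to one alkene face and so sets the future C4 stereocentre (S epoxide).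

Step 3
Reactants: 3 [(2S)-2-{[(4-methoxybenzyl)oxy]methyl}oxiran-2-yl]methanol; 4 propyne
Product: 6 (2R)-2-{[(4-methoxybenzyl)oxy]methyl}hex-4-yne-1,2-diol, via prop-1-ynyllithium 5 (not isolated)
Conditions: propyne (3.5 equiv), n-BuLi (3.2 equiv), THF, –78 °C; BF3·OEt2; then 3, –78 °C; NH4Cl quench
Reagents that add atoms: none
Why: BF3-promoted alkynylation of an epoxide (Yamaguchi type), in which the acetylide attacks the unsubstituted epoxide CH2 in an SN2 opening after the first equivalent has deprotonated the hydroxyl, so the quaternary stereocentre is not touched and the low temperature suppresses Payne-type equilibration.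

Step 4
Reactants: 6 (2R)-2-{[(4-methoxybenzyl)oxy]methyl}hex-4-yne-1,2-diol
Product: 7 (4S)-4-(but-2-yn-1-yl)-4-{[(4-methoxybenzyl)oxy]methyl}-2,2-dimethyl-1,3-dioxolane
Conditions: Me2C(OMe)2, PPTS (cat.), CH2Cl2, rt
Reagents that add atoms: 2,2-dimethoxypropane COC(C)(C)OC
Why: Acid-catalysed transacetalisation, in which only the primary/tertiary 1,2-diol can close a dioxolane because the third oxygen is blocked as the PMB ether.

Step 5
Reactants: 7 (4S)-4-(but-2-yn-1-yl)-4-{[(4-methoxybenzyl)oxy]methyl}-2,2-dimethyl-1,3-dioxolane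
Product: 8 [(4S)-4-(but-2-yn-1-yl)-2,2-dimethyl-1,3-dioxolan-4-yl]methanol
Conditions: DDQ, CH2Cl2/pH 7 buffer (10:1), 0 °C to rt
Reagents that add atoms: none
Why: Oxidative cleavage of the PMB ether by benzylic hydride abstraction, run buffered so that the acetonide and the alkyne are left alone.

Step 6
Reactants: 8 [(4S)-4-(but-2-yn-1-yl)-2,2-dimethyl-1,3-dioxolan-4-yl]methanol
Product: 9 (4R)-4-(but-2-yn-1-yl)-2,2-dimethyl-1,3-dioxolane-4-carbaldehyde
Conditions: Dess–Martin periodinane, NaHCO3, CH2Cl2, 0 °C to rt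
Reagents that add atoms: none
Why: Dess–Martin oxidation of a neopentyl primary alcohol to an aldehyde that has no α-hydrogen and therefore cannot epimerise.

Step 7
Reactants: 9 (4R)-4-(but-2-yn-1-yl)-2,2-dimethyl-1,3-dioxolane-4-carbaldehyde; 10 (4R)-4-benzyl-3-propanoyl-1,3-oxazolidin-2-one
Product: 12 (4R)-4-benzyl-3-{(2R,3R)-3-[(4R)-4-(but-2-yn-1-yl)-2,2-dimethyl-1,3-dioxolan-4-yl]-3-hydroxy-2-methylpropanoyl}-1,3-oxazolidin-2-one, via dibutylboron Z-enolate 11 (not isolated)
Conditions: Bu2BOTf, iPr2NEt, CH2Cl2, 0 °C; then 9, –78 °C to 0 °C; pH 7 buffer, MeOH, H2O2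
Reagents that add atoms: none
Why: Evans syn-aldol reaction, in which the Z-boron enolate reacts through a Zimmerman–Traxler chair on the face dictated by the (R)-benzyl auxiliary and so sets C2 as R, while the C3 carbinol centre (R, syn) is removed later by oxidation.

Step 8
Reactants: 12 aldol adduct (as named in step 7)
Product: 13 (4R)-4-benzyl-3-{(2R,3R)-3-[(4R)-4-(but-2-yn-1-yl)-2,2-dimethyl-1,3-dioxolan-4-yl]-2-methyl-3-[(triethylsilyl)oxy]propanoyl}-1,3-oxazolidin-2-one
Conditions: Et3SiOTf, 2,6-lutidine, CH2Cl2, –78 °C to 0 °C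
Reagents that add atoms: triethylsilyl trifluoromethanesulfonate CC[Si](CC)(CC)OS(=O)(=O)C(F)(F)F
Why: Silylation of a hindered secondary alcohol with a silyl triflate and a non-nucleophilic base, mild enough to leave the acetonide intact.

Step 9
Reactants: 13 silyl ether imide (as named in step 8)
Product: 14 (2R,3R)-3-[(4R)-4-(but-2-yn-1-yl)-2,2-dimethyl-1,3-dioxolan-4-yl]-2-methyl-3-[(triethylsilyl)oxy]propanoic acid
Conditions: LiOH, H2O2, THF/H2O, 0 °C; Na2SO3; KHSO4 to pH 4
Reagents that add atoms: hydrogen peroxide OO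
Why: Hydroperoxide cleavage of the N-acyl oxazolidinone at the exocyclic carbonyl, which does not epimerise C2 and leaves the silyl ether and acetonide in place.

Step 10
Reactants: 10 (4R)-4-benzyl-3-propanoyl-1,3-oxazolidin-2-one; 15 2,3-dibromoprop-1-ene
Product: 17 (4R)-4-benzyl-3-[(2S)-4-bromo-2-methylpent-4-enoyl]-1,3-oxazolidin-2-one, via sodium Z-enolate 16 (not isolated)
Conditions: NaN(SiMe3)2, THF, –78 °C; then 15, –78 °C to –40 °C
Reagents that add atoms: none
Why: Evans asymmetric alkylation, in which the chelated Z-enolate is alkylated by the allylic bromide on the face away from the benzyl group and so sets the future C8 stereocentre as S.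

Step 11
Reactants: 17 (4R)-4-benzyl-3-[(2S)-4-bromo-2-methylpent-4-enoyl]-1,3-oxazolidin-2-one
Product: 18 (2S)-4-bromo-2-methylpent-4-en-1-ol
Conditions: LiBH4, MeOH (1 equiv), Et2O, 0 °C
Reagents that add atoms: none
Why: Reductive removal of the auxiliary by borohydride attack at the exocyclic carbonyl, under which the vinyl bromide and the stereocentre are inert.

Step 12
Reactants: 18 (2S)-4-bromo-2-methylpent-4-en-1-ol
Product: 19 (2S)-4-bromo-2-methylpent-4-enal
Conditions: Dess–Martin periodinane, NaHCO3, CH2Cl2, 0 °C to rt; used without delay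
Reagents that add atoms: none
Why: Dess–Martin oxidation under buffered, non-basic conditions, so the α-methyl stereocentre of the aldehyde is not enolised.

Step 13
Reactants: 19 (2S)-4-bromo-2-methylpent-4-enal
Product: 20 (4S)-2-bromo-4-methylhex-1-en-5-yne
Conditions: MeC(O)C(N2)P(O)(OMe)2, K2CO3, MeOH, 0 °C to rt
Reagents that add atoms: dimethyl (1-diazo-2-oxopropyl)phosphonate COP(=O)(OC)C(=[N+]=[N-])C(C)=O
Why: Seyferth–Gilbert homologation in the Ohira–Bestmann form, in which addition of the diazophosphonate anion, loss of phosphate and nitrogen and a 1,2-hydrogen shift give the terminal alkyne faster than the aldehyde enolises at 0 °C.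

Step 14
Reactants: 20 (4S)-2-bromo-4-methylhex-1-en-5-yne
Product: 22 (4S)-2-bromo-4-methylhept-1-en-5-yne, via lithium acetylide 21 (not isolated)
Conditions: LiN(iPr)2 (1.05 equiv), THF, –78 °C; MeI, –78 °C to rt
Reagents that add atoms: iodomethane CI
Why: Deprotonation of the terminal alkyne by an amide base, which does not undergo bromine–lithium exchange with the vinyl bromide, followed by SN2 methylation of the acetylide.

Step 15
Reactants: 23 (3R)-pent-1-yn-3-ol
Product: 25 (1E,3R)-1-iodo-2-methylpent-1-en-3-ol, via alkenylalane 24 (not isolated)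
Conditions: AlMe3 (3 equiv), Cp2ZrCl2 (0.3 equiv), CH2Cl2, 0 °C to rt; then I2, THF, –30 °C to 0 °C; aq. Na2S2O3
Reagents that add atoms: trimethylaluminium C[Al](C)C; iodine II
Why: Negishi zirconium-catalysed carboalumination, a syn addition of CH3 and aluminium that places CH3 on the internal carbon, followed by iodinolysis with retention to give the E iodide with the carbinol centre untouched.

Step 16
Reactants: 22 (4S)-2-bromo-4-methylhept-1-en-5-yne; 25 (1E,3R)-1-iodo-2-methylpent-1-en-3-ol
Product: 28 (3R,4E,8S)-4,8-dimethyl-6-methylideneundec-4-en-9-yn-3-ol, via alkenyllithium 26 (not isolated), via lithium alkenylborate 27 (not isolated)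
Conditions: 22, t-BuLi (2 equiv), Et2O, –78 °C; 2-isopropoxy-4,4,5,5-tetramethyl-1,3,2-dioxaborolane, –78 °C to rt; then 25, PdCl2(dppf) (5 mol %), aq. K3PO4, DMF, rt to 45 °C
Reagents that add atoms: none
Why: Bromine–lithium exchange, trapping as the borate and Suzuki–Miyaura coupling with the alkenyl iodide form the C10–C11 bond with retention at both alkenes, and the free hydroxyl is tolerated under the aqueous basic conditions.

Step 17
Reactants: 14 silyl ether acid (as named in step 9); 28 (3R,4E,8S)-4,8-dimethyl-6-methylideneundec-4-en-9-yn-3-ol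
Product: 30 (3R,4E,8S)-4,8-dimethyl-6-methylideneundec-4-en-9-yn-3-yl (2R,3R)-3-[(4R)-4-(but-2-yn-1-yl)-2,2-dimethyl-1,3-dioxolan-4-yl]-2-methyl-3-[(triethylsilyl)oxy]propanoate, via mixed anhydride 29 (not isolated)
Conditions: 2,4,6-Cl3C6H2COCl, Et3N, toluene, rt; then 28, DMAP, toluene, rt to 40 °C
Reagents that add atoms: none
Why: Yamaguchi esterification through the mixed anhydride and the acylpyridinium ion, which keeps the C13 configuration because the C–O bond of the alcohol is not broken and does not enolise the β-silyloxy acid at C2.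

Step 18
Reactants: 30 diyne ester (as named in step 17)
Product: 31 cycloalkyne lactone: 14-membered ring O–C1(=O)–C2H(CH3)–C3H(OSiEt3)–C4–C5H2–C6≡C7–C8H(CH3)–C9H2–C10(=CH2)–C11H=C12(CH3)–C13H(Et), with C4 spiro-fused to a 2,2-dimethyl-1,3-dioxolane through its oxygen and its CH2O arm; 2R,3R,4R,8S,13R; 11E
Conditions: (4-MeOC6H4C≡)Mo(OSiPh3)3 (10 mol %), 5 Å molecular sieves, toluene (2 mM), 80 °C
Reagents that add atoms: none
Why: The Mo≡C unit adds to each methyl-capped alkyne in a [2+2] fashion to give metallacyclobutadienes that cyclorevert, so the C6 and C7 termini are taken onto the metal in turn and joined, and but-2-yne is the only co-product, whose uptake by the 5 Å sieves drives the equilibrium forward. The closest known reaction type is ring-closing alkyne metathesis with molybdenum alkylidyne triarylsilanolate catalysts, established for macrocyclic cycloalkyne lactones. The single ring closes by intramolecular union of the two alkyne ends of one chain, giving an endocyclic triple bond in a 14-membered ring large enough to hold the linear C5–C6≡C7–C8 unit, and the 2 mM concentration favours closure over acyclic dimers. No stereocentre is formed, and C2, C3, C4, C8 and C13 are not touched because the catalyst is neither a base nor a protic acid. The selectivity needed is alkyne over alkene: the alkylidyne does not react with the C10=CH2 or C11=C12 bonds. The substrate secures clean turnover by offering no ketone, acidic C–H or free hydroxyl, since C3 is a silyl ether and the C4 diol an acetonide.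

Step 19
Reactants: 31 cycloalkyne lactone silyl ether
Product: 32 cycloalkyne lactone as 31 but with free C3–OH (2R,3R,4R,8S,13R; 11E)
Conditions: HF·pyridine, pyridine, THF, 0 °C to rt
Reagents that add atoms: none
Why: Fluoride cleavage of the triethylsilyl ether under buffered conditions that leave the acetonide and the lactone intact.

Step 20
Reactants: 32 C3 alcohol
Product: 33 cycloalkyne lactone with C3 ketone and C4 acetonide (2R,4R,8S,13R; 11E)
Conditions: Dess–Martin periodinane, NaHCO3, CH2Cl2, 0 °C to rt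
Reagents that add atoms: none
Why: Dess–Martin oxidation of the only free hydroxyl, under buffered neutral conditions that keep the C2 configuration set in step 7.

Step 21
Reactants: 33 keto acetonide
Product: 34 cycloalkyne lactone with C3 ketone, free C4–OH and C4–CH2OH (2R,4R,8S,13R; 11E)
Conditions: AcOH/H2O/THF (4:1:1), 40 °C
Reagents that add atoms: none
Why: Hydrolysis of a terminal-type dioxolane with a weak acid, chosen so that the allylic C13–O bond is not ionised and acid-catalysed enolisation at C2 stays slow.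

Step 22
Reactants: 34 keto diol cycloalkyne
Product: 35 alkenylstannane: macrolactone as 34 with C6(SnBu3)=C7H, C5 trans to C8 (6Z by CIP; 2R,4R,8S,13R; 11E)
Conditions: [Cp*RuCl]4 (2.5 mol %), Bu3SnH (1.2 equiv, slow addition), CH2Cl2, rt
Reagents that add atoms: tributyltin hydride CCCC[SnH](CCCC)CCCC
Why: Hydroxyl-directed ruthenium-catalysed trans-hydrostannation, in which the homopropargylic C4–OH (helped by the primary hydroxyl on the same side) hydrogen-bonds to the chloride on ruthenium, so tin goes to the proximal C6 and hydrogen to C7 on the opposite face, while the diene, hindered in its s-cis form by the C12 methyl group, is not expected to bind the metal.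

Step 23
Reactants: 35 alkenylstannane
Product: 36 (3R,5R,7E,9S,12E,14R)-14-ethyl-5-hydroxy-5-(hydroxymethyl)-3,7,9,13-tetramethyl-11-methylidene-1-oxacyclotetradeca-7,12-diene-2,4-dione (the target; 2R,4R,6E,8S,11E,13R in the C1–C13 numbering)
Conditions: MeI, copper thiophene-2-carboxylate (CuO2CC4H3S), [Ph2PO2][NBu4], Pd(PPh3)4 (10 mol %), DMF, rt
Reagents that add atoms: iodomethane CI
Why: Copper-mediated, palladium-catalysed Stille-type methylation, in which tin–copper exchange (the phosphinate traps Bu3Sn) and coupling with MeI replace tin by CH3 with retention, giving the 6E alkene under near-neutral conditions that spare the 2-methyl-3-keto lactone and the free hydroxyls.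

**Compound list**

1 | 2-methylenepropane-1,3-diol | C=C(CO)CO | starting material
2 | 2-{[(4-methoxybenzyl)oxy]methyl}prop-2-en-1-ol | C=C(CO)COCc1ccc(OC)cc1 | intermediate
3 | [(2S)-2-{[(4-methoxybenzyl)oxy]methyl}oxiran-2-yl]methanol | OC[C@@]1(COCc2ccc(OC)cc2)CO1 | intermediate
4 | propyne | CC#C | starting material
5 | prop-1-ynyllithium (not isolated) | [Li]C#CC | intermediate
6 | (2R)-2-{[(4-methoxybenzyl)oxy]methyl}hex-4-yne-1,2-diol | OC[C@@](O)(COCc1ccc(OC)cc1)CC#CC | intermediate
7 | (4S)-4-(but-2-yn-1-yl)-4-{[(4-methoxybenzyl)oxy]methyl}-2,2-dimethyl-1,3-dioxolane | CC#CC[C@]1(COCc2ccc(OC)cc2)COC(C)(C)O1 | intermediate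
8 | [(4S)-4-(but-2-yn-1-yl)-2,2-dimethyl-1,3-dioxolan-4-yl]methanol | CC#CC[C@]1(CO)COC(C)(C)O1 | intermediate
9 | (4R)-4-(but-2-yn-1-yl)-2,2-dimethyl-1,3-dioxolane-4-carbaldehyde | CC#CC[C@]1(C=O)COC(C)(C)O1 | intermediate
10 | (4R)-4-benzyl-3-propanoyl-1,3-oxazolidin-2-one | CCC(=O)N1[C@H](Cc2ccccc2)COC1=O | starting material
11 | dibutylboron Z-enolate of 10 (not isolated) | C/C=C(\OB(CCCC)CCCC)N1[C@H](Cc2ccccc2)COC1=O | intermediate
12 | (4R)-4-benzyl-3-{(2R,3R)-3-[(4R)-4-(but-2-yn-1-yl)-2,2-dimethyl-1,3-dioxolan-4-yl]-3-hydroxy-2-methylpropanoyl}-1,3-oxazolidin-2-one | CC#CC[C@@]1(COC(C)(C)O1)[C@H](O)[C@@H](C)C(=O)N2[C@H](Cc3ccccc3)COC2=O | intermediate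
13 | triethylsilyl ether of 12 at the C3 hydroxyl | CC#CC[C@@]1(COC(C)(C)O1)[C@H](O[Si](CC)(CC)CC)[C@@H](C)C(=O)N2[C@H](Cc3ccccc3)COC2=O | intermediate
14 | (2R,3R)-3-[(4R)-4-(but-2-yn-1-yl)-2,2-dimethyl-1,3-dioxolan-4-yl]-2-methyl-3-[(triethylsilyl)oxy]propanoic acid | CC#CC[C@@]1(COC(C)(C)O1)[C@H](O[Si](CC)(CC)CC)[C@@H](C)C(O)=O | intermediate
15 | 2,3-dibromoprop-1-ene | C=C(Br)CBr | starting material
16 | sodium Z-enolate of 10 (not isolated) | C/C=C(\[O-])N1[C@H](Cc2ccccc2)COC1=O.[Na+] | intermediate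
17 | (4R)-4-benzyl-3-[(2S)-4-bromo-2-methylpent-4-enoyl]-1,3-oxazolidin-2-one | C=C(Br)C[C@H](C)C(=O)N1[C@H](Cc2ccccc2)COC1=O | intermediate
18 | (2S)-4-bromo-2-methylpent-4-en-1-ol | C=C(Br)C[C@H](C)CO | intermediate
19 | (2S)-4-bromo-2-methylpent-4-enal | C=C(Br)C[C@H](C)C=O | intermediate
20 | (4S)-2-bromo-4-methylhex-1-en-5-yne | C=C(Br)C[C@H](C)C#C | intermediate
21 | lithium acetylide of 20 (not isolated) | C=C(Br)C[C@H](C)C#C[Li] | intermediate
22 | (4S)-2-bromo-4-methylhept-1-en-5-yne | C=C(Br)C[C@H](C)C#CC | intermediate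
23 | (3R)-pent-1-yn-3-ol | C#C[C@@H](CC)O | starting material
24 | [(1E,3R)-3-(dimethylalumanyloxy)-2-methylpent-1-en-1-yl]dimethylalumane (not isolated) | CC[C@@H](O[Al](C)C)/C(C)=C/[Al](C)C | intermediate
25 | (1E,3R)-1-iodo-2-methylpent-1-en-3-ol | CC[C@@H](O)/C(C)=C/I | intermediate
26 | [(4S)-4-methylhept-1-en-5-yn-2-yl]lithium (not isolated) | [Li]C(=C)C[C@H](C)C#CC | intermediate
27 | lithium isopropoxy(pinacolato)[(4S)-4-methylhept-1-en-5-yn-2-yl]borate (not isolated) | [Li+].CC#C[C@@H](C)CC(=C)[B-]1(OC(C)C)OC(C)(C)C(C)(C)O1 | intermediate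
28 | (3R,4E,8S)-4,8-dimethyl-6-methylideneundec-4-en-9-yn-3-ol | CC#C[C@@H](C)CC(=C)/C=C(\C)[C@@H](CC)O | intermediate
29 | mixed anhydride of 14 with 2,4,6-trichlorobenzoic acid (not isolated) | CC#CC[C@@]1(COC(C)(C)O1)[C@H](O[Si](CC)(CC)CC)[C@@H](C)C(=O)OC(=O)c2c(Cl)cc(Cl)cc2Cl | intermediate
30 | (3R,4E,8S)-4,8-dimethyl-6-methylideneundec-4-en-9-yn-3-yl (2R,3R)-3-[(4R)-4-(but-2-yn-1-yl)-2,2-dimethyl-1,3-dioxolan-4-yl]-2-methyl-3-[(triethylsilyl)oxy]propanoate (precursor of the key step) | CC#C[C@@H](C)CC(=C)/C=C(\C)[C@@H](CC)OC(=O)[C@H](C)[C@@H](O[Si](CC)(CC)CC)[C@](O1)(COC1(C)C)CC#CC | intermediate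
31 | 14-membered cycloalkyne lactone: C6≡C7, C3–OSiEt3, C4 diol as acetonide (product of the key step; 2R,3R,4R,8S,13R; 11E) | C=C1/C=C(\C)[C@@H](CC)OC(=O)[C@H](C)[C@@H](O[Si](CC)(CC)CC)[C@](O2)(COC2(C)C)CC#C[C@@H](C)C1 | intermediate
32 | cycloalkyne lactone with free C3–OH, C4 diol as acetonide | C=C1/C=C(\C)[C@@H](CC)OC(=O)[C@H](C)[C@@H](O)[C@](O2)(COC2(C)C)CC#C[C@@H](C)C1 | intermediate
33 | cycloalkyne lactone with C3 ketone, C4 diol as acetonide | C=C1/C=C(\C)[C@@H](CC)OC(=O)[C@H](C)C(=O)[C@](O2)(COC2(C)C)CC#C[C@@H](C)C1 | intermediate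
34 | cycloalkyne lactone with C3 ketone, free C4–OH and C4–CH2OH | C=C1/C=C(\C)[C@@H](CC)OC(=O)[C@H](C)C(=O)[C@](O)(CO)CC#C[C@@H](C)C1 | intermediate
35 | C6-tributylstannyl alkene, C5 trans to C8 | C=C1/C=C(\C)[C@@H](CC)OC(=O)[C@H](C)C(=O)[C@](O)(CO)C/C([Sn](CCCC)(CCCC)CCCC)=C/[C@@H](C)C1 | intermediate
36 | (3R,5R,7E,9S,12E,14R)-14-ethyl-5-hydroxy-5-(hydroxymethyl)-3,7,9,13-tetramethyl-11-methylidene-1-oxacyclotetradeca-7,12-diene-2,4-dione | C=C1/C=C(\C)[C@@H](CC)OC(=O)[C@H](C)C(=O)[C@](O)(CO)C/C(C)=C/[C@@H](C)C1 | target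

**Step count and risks**

Total step count: 23. Longest linear sequence: 16 steps (steps 1–9, then 17–23); the alcohol branch (steps 10–16) joins at step 17.

Steps most likely to fail:

1. Step 18. Intermolecular metathesis to acyclic dimers and oligomers may outrun ring closure, or the catalyst may decay before the α-branched C7 alkyne is engaged. The fallback puts the C6≡C7 bond in place before any ring exists and closes the ring at the lactone C–O bond. It sets out from epoxy alcohol 3 and bromo-enyne 20 (with 10 and 25 as in the main route). Lithium acetylide 21 (from 20 with n-BuLi, THF, –78 °C, 2.5 equiv) opens 3 under BF3·OEt2 to give diol F1. Me2C(OMe)2/PPTS gives acetonide F2, DDQ gives primary alcohol F3 and Dess–Martin oxidation gives aldehyde F4. The Evans aldol reaction with 10 (Bu2BOTf, iPr2NEt) gives syn adduct F5, Et3SiOTf/2,6-lutidine gives silyl ether F6, and LiOH/H2O2 gives acid F7. Separately, Miyaura borylation of 25 (B2pin2, PdCl2(dppf), KOPh, toluene, 50 °C) gives alkenylboronate F8. Suzuki coupling of F7 with F8 (Pd(PPh3)4, aq. K3PO4, THF) gives seco acid F9, and Yamaguchi macrolactonisation at high dilution comes back to the route at cycloalkyne 31.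

2. Step 22. Tin may be delivered to C7 instead of C6, or turnover may stall, if the C4 hydroxyl is tied up in a hydrogen bond to the C3 ketone or the ruthenium is held by the diene. The fallback moves hydrostannation and methylation ahead of ketone formation. It sets out from hydroxy acetonide 32. AcOH/H2O/THF gives triol F10, in which all three hydroxyls lie on the C5 side of the alkyne. [Cp*RuCl]4/Bu3SnH gives stannane F11, and the methyl-for-tin exchange of step 23 gives methylated triol F12. TBSCl/imidazole silylates the primary hydroxyl to give silyl ether F13, and Parikh–Doering oxidation (SO3·pyridine, DMSO, iPr2NEt) of the C3 hydroxyl gives keto silyl ether F14. HF·pyridine then comes back to the route at target 36.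

3. Step 23. Protodestannation at the hindered C6 position may outrun methyl transfer. The fallback reverses the polarity of the coupling. It sets out from stannane 35: iodine in CH2Cl2 at –20 °C gives alkenyl iodide F15 with retention, and a base-free Stille coupling with Me4Sn (Pd2(dba)3, AsPh3, NMP, 50 °C) comes back to the route at target 36.

**Further compounds**

F1 | step 18 | (2R)-2-{[(4-methoxybenzyl)oxy]methyl}-2-hydroxy chain diol bearing the C6≡C7 alkyne and the 2-bromoallyl end: (2R,7S)-9-bromo-2-{[(4-methoxybenzyl)oxy]methyl}-7-methyldec-9-en-4-yne-1,2-diol | OC[C@@](O)(COCc1ccc(OC)cc1)CC#C[C@@H](C)CC(Br)=C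
F2 | step 18 | acetonide of F1 (primary/tertiary diol) | C=C(Br)C[C@H](C)C#CC[C@]1(COCc2ccc(OC)cc2)COC(C)(C)O1
F3 | step 18 | primary alcohol from F2 after PMB removal | C=C(Br)C[C@H](C)C#CC[C@]1(CO)COC(C)(C)O1
F4 | step 18 | aldehyde from F3 | C=C(Br)C[C@H](C)C#CC[C@]1(C=O)COC(C)(C)O1
F5 | step 18 | Evans syn-aldol adduct of F4 with 10 | C=C(Br)C[C@H](C)C#CC[C@@]1(COC(C)(C)O1)[C@H](O)[C@@H](C)C(=O)N2[C@H](Cc3ccccc3)COC2=O
F6 | step 18 | triethylsilyl ether of F5 | C=C(Br)C[C@H](C)C#CC[C@@]1(COC(C)(C)O1)[C@H](O[Si](CC)(CC)CC)[C@@H](C)C(=O)N2[C@H](Cc3ccccc3)COC2=O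
F7 | step 18 | carboxylic acid from F6 | C=C(Br)C[C@H](C)C#CC[C@@]1(COC(C)(C)O1)[C@H](O[Si](CC)(CC)CC)[C@@H](C)C(O)=O
F8 | step 18 | (1E,3R)-2-methyl-1-(4,4,5,5-tetramethyl-1,3,2-dioxaborolan-2-yl)pent-1-en-3-ol | CC[C@@H](O)/C(C)=C/B1OC(C)(C)C(C)(C)O1
F9 | step 18 | seco acid with C6≡C7 alkyne, C3–OSiEt3, C4 acetonide and free C13–OH | CC[C@@H](O)/C(C)=C/C(=C)C[C@H](C)C#CC[C@@]1(COC(C)(C)O1)[C@H](O[Si](CC)(CC)CC)[C@@H](C)C(O)=O
F10 | step 22 | cycloalkyne lactone triol (C3–OH, C4–OH, C4–CH2OH) | C=C1/C=C(\C)[C@@H](CC)OC(=O)[C@H](C)[C@@H](O)[C@](O)(CO)CC#C[C@@H](C)C1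
F11 | step 22 | C6-tributylstannyl alkene triol | C=C1/C=C(\C)[C@@H](CC)OC(=O)[C@H](C)[C@@H](O)[C@](O)(CO)C/C([Sn](CCCC)(CCCC)CCCC)=C/[C@@H](C)C1
F12 | step 22 | C6-methyl (6E) alkene triol | C=C1/C=C(\C)[C@@H](CC)OC(=O)[C@H](C)[C@@H](O)[C@](O)(CO)C/C(C)=C/[C@@H](C)C1
F13 | step 22 | primary tert-butyldimethylsilyl ether of F12 | C=C1/C=C(\C)[C@@H](CC)OC(=O)[C@H](C)[C@@H](O)[C@](O)(CO[Si](C)(C)C(C)(C)C)C/C(C)=C/[C@@H](C)C1
F14 | step 22 | C3 ketone with primary tert-butyldimethylsilyl ether | C=C1/C=C(\C)[C@@H](CC)OC(=O)[C@H](C)C(=O)[C@](O)(CO[Si](C)(C)C(C)(C)C)C/C(C)=C/[C@@H](C)C1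
F15 | step 23 | C6-iodo alkene (C5 trans to C8) keto diol | C=C1/C=C(\C)[C@@H](CC)OC(=O)[C@H](C)C(=O)[C@](O)(CO)C/C(I)=C/[C@@H](C)C1
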